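**Plan**

1. Retrosynthesis first removes the central O-benzyl group and the two C3' silyl groups. Each outer naphthalene is then cut at C4a'–C4' and C2'–C3' (primed locants: C1' carries OH, C4' is bonded to the central naphthalene, C8' carries OMe). This gives the central 2,4-diyne 6 and two molecules of bromo ketone 10; the two C(sp2)–C(sp) bonds of 6 lead back to dibromide 4.
2. Enabling feature: in each outer unit the phenol ring C1'(OH)–C2'(H)–C3'(H)–C4'(aryl)–C4a'–C8a' is fused to a benzo ring with OMe at C8'. C8a', C1' and C2' map onto the ring carbon, carbonyl carbon and methyl carbon of a 2-bromo-6-methoxyacetophenone, C4a' onto its brominated carbon, and C3'/C4' onto an alkyne on the central ring.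
3. Forward: the central naphthalene is bought intact (1), then monomethylated, dibrominated at C2/C4, benzylated and dialkynylated. Both outer phenol rings close together in step 7; hydrogenolysis and protodesilylation finish the synthesis.
4. Stereochemistry: the target has no stereocentre and its SMILES carries no axial descriptor, so nothing has to be controlled.

Key step: step 7

Remark on the chemistry: the two biaryl axes of the target are flanked only by OH, H and peri C–H and are assumed to rotate at ambient temperature. The silylated intermediates 12 and 13 may be mixtures of slowly interconverting atropisomers, which converge once silicon is removed.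

**Route**

Step 1
Reactants: 1 naphthalene-1,8-diol
Product: 2 8-methoxynaphthalen-1-ol
Conditions: MeI (1.1 equiv), K2CO3 (1.1 equiv), acetone, reflux
Reagents that add atoms: iodomethane, CI
Why: Williamson ether synthesis; the peri diol gives its monoanion selectively and the remaining hydroxyl, hydrogen-bonded to the new methoxy oxygen, is far less acidic, so the alkylation should stop at the monoether.

Step 2
Reactants: 2 8-methoxynaphthalen-1-ol
Product: 3 2,4-dibromo-8-methoxynaphthalen-1-ol
Conditions: NBS (2.05 equiv), i-Pr2NH (10 mol %), dry CH2Cl2, 0 °C, dark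
Reagents that add atoms: N-bromosuccinimide, O=C1CCC(=O)N1Br
Why: Electrophilic aromatic bromination; the free hydroxyl (a stronger donor than the hydrogen-bond-accepting methoxy group) should direct both bromines to its own ring at C4 (para) and C2 (ortho, amine-assisted delivery), and dry conditions with two equivalents avoid oxidation to a bromonaphthoquinone.

Step 3
Reactants: 3 2,4-dibromo-8-methoxynaphthalen-1-ol
Product: 4 1-(benzyloxy)-2,4-dibromo-8-methoxynaphthalene
Conditions: BnBr (1.2 equiv), K2CO3 (1.5 equiv), DMF, 50 °C
Reagents that add atoms: benzyl bromide, BrCc1ccccc1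
Why: Williamson O-benzylation of an acidic dibromonaphthol is routine, and the benzyl ether survives the later palladium and base steps and leaves by hydrogenolysis.

Step 4
Reactants: 4 1-(benzyloxy)-2,4-dibromo-8-methoxynaphthalene; 5 ethynyltrimethylsilane (3 equiv)
Product: 6 1-(benzyloxy)-8-methoxy-2,4-bis[(trimethylsilyl)ethynyl]naphthalene
Conditions: PdCl2(PhCN)2 (5 mol %), [HP(t-Bu)3]BF4 (10 mol %), CuI (5 mol %), i-Pr2NH, 1,4-dioxane, rt → 45 °C
Reagents that add atoms: none
Why: Twofold Sonogashira coupling; palladium carrying the bulky, electron-rich P(t-Bu)3 couples electron-rich and ortho-substituted aryl bromides with terminal alkynes near room temperature, mild enough to keep both alkynyl C–Si bonds.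

Step 5
Reactants: 7 2-bromo-6-methoxybenzoic acid
Product: 9 2-bromo-N,6-dimethoxy-N-methylbenzamide, via 2-bromo-6-methoxybenzoyl chloride 8 (not isolated)
Conditions: (COCl)2, DMF (cat.), CH2Cl2, rt; concentrate; then MeNH(OMe)·HCl, Et3N, CH2Cl2, 0 °C → rt
Reagents that add atoms: N,O-dimethylhydroxylamine hydrochloride, CNOC.Cl; oxalyl chloride, O=C(Cl)C(Cl)=O (its chlorine is found only in 8)
Why: Acid chloride formation followed by N-acylation (Weinreb amide synthesis); the acid chloride overcomes the hindrance of the 2,6-disubstituted benzoic acid.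

Step 6
Reactants: 9 2-bromo-N,6-dimethoxy-N-methylbenzamide
Product: 10 1-(2-bromo-6-methoxyphenyl)ethan-1-one
Conditions: MeMgBr (2 equiv), THF, 0 °C → rt; then 1 M HCl
Reagents that add atoms: methylmagnesium bromide, C[Mg]Br
Why: Weinreb ketone synthesis; the chelated tetrahedral magnesium adduct stops at single addition and the aryl bromide is inert to the Grignard reagent.

Step 7
Reactants: 6 1-(benzyloxy)-8-methoxy-2,4-bis[(trimethylsilyl)ethynyl]naphthalene; 10 1-(2-bromo-6-methoxyphenyl)ethan-1-one (3 equiv, added in portions)
Product: 12 1-(benzyloxy)-2,4-bis[4-hydroxy-5-methoxy-2-(trimethylsilyl)naphthalen-1-yl]-8-methoxynaphthalene, via mono-annulated alkynyl naphthol 11 (not isolated)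
Conditions: Pd(OAc)2 (10 mol %), [HP(t-Bu)3]BF4 (20 mol %), anhydrous Cs2CO3 (6 equiv), CsOPiv (30 mol %), 1,4-dioxane, 100 °C
Reagents that add atoms: none
Why: Proposed new method: zerovalent palladium inserts into the C–Br bond of 10, the arylpalladium bromide adds syn across a silylalkyne of 6 with the aryl group going to the naphthyl-bearing carbon and palladium to the silyl-bearing carbon, carbonate (relayed by pivalate) deprotonates the neighbouring acetyl group to give a seven-membered C-bound palladium enolate, and C(sp2)–C(sp3) reductive elimination followed by keto–enol tautomerisation gives the naphthol and returns zerovalent palladium; the sequence then repeats on the second alkyne of 11 (the less hindered C4 alkyne is expected to react first, and the other order converges on 12). The closest known reaction types are the Larock carboannulation of internal alkynes by ortho-haloaryl carbon nucleophiles and the intramolecular palladium-catalysed alpha-alkenylation of ketones under carbonate or alkoxide base, whereas ortho-bromoaryl ketones and alkynes otherwise tend to give indenols. Each new ring is a six-membered carbocycle closed in a formal [4+2] benzannulation, the four-carbon unit C4a'–C8a'–C1'–C2' of the ketone spanning the two alkyne carbons, with closure by reductive elimination from the seven-membered palladacycle and aromatisation as driving force. No stereocentre arises, and 12 may form as a mixture of atropisomers about the two hindered axes, which is of no consequence. The step needs silicon next to palladium after insertion, which the bulk of the trimethylsilyl group and the stabilised alpha-silyl C–Pd bond should secure, and it needs enolate C-alkenylation instead of vinyl addition to the carbonyl group, which is favoured because the indenol pathway leaves divalent palladium that cannot turn over in an aprotic medium free of reductants and because the twisted, doubly ortho-substituted ketone is a poor electrophile. The sparingly soluble carbonate keeps free enolate low so that intermolecular alpha-arylation of 10 stays behind the intramolecular capture, and the C6 methoxy group of 10 fixes the peri OH/OMe pattern because the only other ortho position is occupied.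

Step 8
Reactants: 12 1-(benzyloxy)-2,4-bis[4-hydroxy-5-methoxy-2-(trimethylsilyl)naphthalen-1-yl]-8-methoxynaphthalene
Product: 13 2,4-bis[4-hydroxy-5-methoxy-2-(trimethylsilyl)naphthalen-1-yl]-8-methoxynaphthalen-1-ol
Conditions: H2 (1 atm), 10% Pd/C, EtOAc–MeOH, rt
Reagents that add atoms: none
Why: Catalytic hydrogenolysis of a benzyl aryl ether leaves arylsilanes, methyl ethers and naphthalene rings untouched at 1 atm, and doing it before the acid step means no benzyl cation is released among electron-rich naphthols.

Step 9
Reactants: 13 2,4-bis[4-hydroxy-5-methoxy-2-(trimethylsilyl)naphthalen-1-yl]-8-methoxynaphthalen-1-ol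
Product: 14 2,4-bis(4-hydroxy-5-methoxynaphthalen-1-yl)-8-methoxynaphthalen-1-ol
Conditions: CF3CO2H–CH2Cl2 (1:1), H2O (5 equiv), Ar, 0 °C → rt
Reagents that add atoms: none
Why: Electrophilic ipso-protodesilylation of an aryltrimethylsilane (ipso protonation stabilised by the beta-silicon effect), helped here by relief of strain between each silyl group and its neighbouring biaryl axis, while phenols and methyl ethers are stable to trifluoroacetic acid.

**Compound list**

1 | naphthalene-1,8-diol | Oc1cccc2cccc(O)c12 | starting material
2 | 8-methoxynaphthalen-1-ol | COc1cccc2cccc(O)c12 | intermediate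
3 | 2,4-dibromo-8-methoxynaphthalen-1-ol | COc1cccc2c(Br)cc(Br)c(O)c12 | intermediate
4 | 1-(benzyloxy)-2,4-dibromo-8-methoxynaphthalene | COc1cccc2c(Br)cc(Br)c(OCc3ccccc3)c12 | intermediate
5 | ethynyltrimethylsilane | C#C[Si](C)(C)C | starting material
6 | 1-(benzyloxy)-8-methoxy-2,4-bis[(trimethylsilyl)ethynyl]naphthalene | COc1cccc2c(C#C[Si](C)(C)C)cc(C#C[Si](C)(C)C)c(OCc3ccccc3)c12 | intermediate
7 | 2-bromo-6-methoxybenzoic acid | COc1cccc(Br)c1C(=O)O | starting material
8 | 2-bromo-6-methoxybenzoyl chloride | COc1cccc(Br)c1C(=O)Cl | intermediate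
9 | 2-bromo-N,6-dimethoxy-N-methylbenzamide | COc1cccc(Br)c1C(=O)N(C)OC | intermediate
10 | 1-(2-bromo-6-methoxyphenyl)ethan-1-one | COc1cccc(Br)c1C(C)=O | intermediate
11 | 4-[4-(benzyloxy)-5-methoxy-3-[(trimethylsilyl)ethynyl]naphthalen-1-yl]-8-methoxy-3-(trimethylsilyl)naphthalen-1-ol | COc1cccc2c(-c3c([Si](C)(C)C)cc(O)c4c(OC)cccc34)cc(C#C[Si](C)(C)C)c(OCc3ccccc3)c12 | intermediate
12 | 1-(benzyloxy)-2,4-bis[4-hydroxy-5-methoxy-2-(trimethylsilyl)naphthalen-1-yl]-8-methoxynaphthalene | COc1cccc2c(-c3c([Si](C)(C)C)cc(O)c4c(OC)cccc34)cc(-c3c([Si](C)(C)C)cc(O)c4c(OC)cccc34)c(OCc3ccccc3)c12 | intermediate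
13 | 2,4-bis[4-hydroxy-5-methoxy-2-(trimethylsilyl)naphthalen-1-yl]-8-methoxynaphthalen-1-ol | COc1cccc2c(-c3c([Si](C)(C)C)cc(O)c4c(OC)cccc34)cc(-c3c([Si](C)(C)C)cc(O)c4c(OC)cccc34)c(O)c12 | intermediate
14 | 2,4-bis(4-hydroxy-5-methoxynaphthalen-1-yl)-8-methoxynaphthalen-1-ol | COc1cccc2c(-c3cc(-c4ccc(O)c5c(OC)cccc45)c4cccc(OC)c4c3O)ccc(O)c12 | target

**Step count**

Total: 9 steps. Longest linear sequence: 7 steps (steps 1, 2, 3, 4, 7, 8, 9).

**Steps most likely to fail**

Step 7 (Proposed new method). The vinylpalladium intermediate may add to the ketone carbonyl or migrate to a neighbouring aryl C–H instead of being captured by the enolate. The free enolate of 10 may be arylated intermolecularly, insertion may occur with the wrong orientation, or the alkynyl silicon may be lost under base before insertion. The fallback uses known cross-coupling and sets out from 2 and 4. Para-monobromination of 2 (NBS, 1 equiv, MeCN, −20 °C) would give 4-bromo-8-methoxynaphthalen-1-ol F1. O-Benzylation (BnBr, K2CO3, DMF) would give 1-(benzyloxy)-4-bromo-8-methoxynaphthalene F2. Miyaura borylation (B2pin2, PdCl2(dppf), KOAc, dioxane, 90 °C) would give 2-[4-(benzyloxy)-5-methoxynaphthalen-1-yl]-4,4,5,5-tetramethyl-1,3,2-dioxaborolane F3. Twofold Suzuki–Miyaura coupling of F3 with 4 (Pd(OAc)2, SPhos, K3PO4, toluene–water, 100 °C) would give 1-(benzyloxy)-2,4-bis[4-(benzyloxy)-5-methoxynaphthalen-1-yl]-8-methoxynaphthalene F4. Hydrogenolysis of all three benzyl ethers (H2, Pd/C) comes back to the route at 14.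

Step 9. Ipso protonation at C3' may be too slow, because the silicon-bearing carbon is meta to the hydroxyl group, and forcing acid may oxidise or degrade the electron-rich triol. The fallback sets out from 12 and replaces protonation by halogenation and reduction. Acetylation (Ac2O, pyridine, DMAP) would give 1-(benzyloxy)-2,4-bis[4-acetoxy-5-methoxy-2-(trimethylsilyl)naphthalen-1-yl]-8-methoxynaphthalene F5. Ipso-iododesilylation (ICl, CH2Cl2, −78 → 0 °C) would give 1-(benzyloxy)-2,4-bis(4-acetoxy-2-iodo-5-methoxynaphthalen-1-yl)-8-methoxynaphthalene F6. Hydrogenolysis (H2, Pd/C, Et3N, EtOAc) would remove both iodides, any adventitious ring iodide and the benzyl group in one operation, giving 2,4-bis(4-acetoxy-5-methoxynaphthalen-1-yl)-8-methoxynaphthalen-1-ol F7. Methanolysis (K2CO3, MeOH) comes back to the route at 14.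

Step 2. Bromination may spill onto the methoxy-bearing ring (C5/C7), or the dibromonaphthol may be over-oxidised to a quinone. The fallback sets out from 2 and uses the much weaker electrophile and oxidant iodine. I2 (2 equiv) with morpholine in MeOH–CH2Cl2 would give 2,4-diiodo-8-methoxynaphthalen-1-ol F8. Benzylation (BnBr, K2CO3, DMF) would give 1-(benzyloxy)-2,4-diiodo-8-methoxynaphthalene F9. Twofold Sonogashira coupling with 5 at room temperature (PdCl2(PPh3)2, CuI, Et3N, THF) comes back to the route at 6.

**Further compounds**

F1 | step 7 | 4-bromo-8-methoxynaphthalen-1-ol | COc1cccc2c(Br)ccc(O)c12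
F2 | step 7 | 1-(benzyloxy)-4-bromo-8-methoxynaphthalene | COc1cccc2c(Br)ccc(OCc3ccccc3)c12
F3 | step 7 | 2-[4-(benzyloxy)-5-methoxynaphthalen-1-yl]-4,4,5,5-tetramethyl-1,3,2-dioxaborolane | COc1cccc2c(B3OC(C)(C)C(C)(C)O3)ccc(OCc3ccccc3)c12
F4 | step 7 | 1-(benzyloxy)-2,4-bis[4-(benzyloxy)-5-methoxynaphthalen-1-yl]-8-methoxynaphthalene | COc1cccc2c(-c3ccc(OCc4ccccc4)c4c(OC)cccc34)cc(-c3ccc(OCc4ccccc4)c4c(OC)cccc34)c(OCc3ccccc3)c12
F5 | step 9 | 1-(benzyloxy)-2,4-bis[4-acetoxy-5-methoxy-2-(trimethylsilyl)naphthalen-1-yl]-8-methoxynaphthalene | COc1cccc2c(-c3c([Si](C)(C)C)cc(OC(C)=O)c4c(OC)cccc34)cc(-c3c([Si](C)(C)C)cc(OC(C)=O)c4c(OC)cccc34)c(OCc3ccccc3)c12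
F6 | step 9 | 1-(benzyloxy)-2,4-bis(4-acetoxy-2-iodo-5-methoxynaphthalen-1-yl)-8-methoxynaphthalene | COc1cccc2c(-c3c(I)cc(OC(C)=O)c4c(OC)cccc34)cc(-c3c(I)cc(OC(C)=O)c4c(OC)cccc34)c(OCc3ccccc3)c12
F7 | step 9 | 2,4-bis(4-acetoxy-5-methoxynaphthalen-1-yl)-8-methoxynaphthalen-1-ol | COc1cccc2c(-c3ccc(OC(C)=O)c4c(OC)cccc34)cc(-c3ccc(OC(C)=O)c4c(OC)cccc34)c(O)c12
F8 | step 2 | 2,4-diiodo-8-methoxynaphthalen-1-ol | COc1cccc2c(I)cc(I)c(O)c12
F9 | step 2 | 1-(benzyloxy)-2,4-diiodo-8-methoxynaphthalene | COc1cccc2c(I)cc(I)c(OCc3ccccc3)c12
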